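**Plan**
- The retrosynthesis first cuts the ether bond between the C2 oxygen of ring B (central ring) and C1 of ring C (the phenol ring), after masking the ring C hydroxyl as a MOM ether. It then takes the C2–O bond of ring B back to C2–I.
- Finally it cuts, in one operation, the ring A oxygen–ring B C1 bond and the ring B C2–I bond.
- Enabling feature: ring B carries the ring A aryloxy group at C1, an oxygen at C2 and a methoxy group at C3. C1 and C2 are therefore the two carbons of the triple bond of 5-allyl-3-methoxybenzyne, and the C3 methoxy group steers the addition.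
- Forward, eugenol supplies all three rings. Its ortho-bromo derivative is turned into the ring B aryne precursor and, as a MOM ether, into the ring C bromide.
- The chain is joined A–O–B first (aryne, phenoxide, iodine donor), the iodide is turned into the phenol dehydrodieugenol B, then B–O–C is made by copper-catalysed coupling and the MOM group is removed.
- The target has no stereocentre; only regiochemistry has to be controlled (ortho-bromination, aryne addition).

Key step: step 3

Remark: of the two silyl triflates that release 5-allyl-3-methoxybenzyne, the one with silicon on the future C1 and triflate on the future C2 is used. It is reached from eugenol through a bromophenol and a retro-Brook shift, whereas its isomer would need a directed lithiation beside an aryl bromide or an allyl group.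

Step 1
Reactants: 1 eugenol (4-allyl-2-methoxyphenol)
Product: 2 4-allyl-2-bromo-6-methoxyphenol
Conditions: NBS, i-Pr2NH (cat.), CH2Cl2, 0 °C, dark
Reagents that add atoms: N-bromosuccinimide, O=C1CCC(=O)N1Br
Why: Amine-catalysed electrophilic aromatic bromination, in which the hydrogen-bonded N-bromoamine should deliver bromine to the only free position ortho to the hydroxyl group, while the activated phenol ring should react with NBS much faster than the isolated terminal alkene when light and radical initiators are excluded.

Step 2
Reactants: 2 4-allyl-2-bromo-6-methoxyphenol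
Product: 5 4-allyl-2-methoxy-6-(trimethylsilyl)phenyl trifluoromethanesulfonate, via aryl trimethylsilyl ether 3 (not isolated), via lithium 2-silylphenoxide 4 (not isolated)
Conditions: HMDS, THF, 70 °C, then evaporation; n-BuLi, THF, −78 °C; Tf2O, −78 °C → 0 °C
Reagents that add atoms: hexamethyldisilazane, C[Si](C)(C)N[Si](C)(C)C; trifluoromethanesulfonic anhydride, O=S(=O)(OS(=O)(=O)C(F)(F)F)C(F)(F)F
Why: O-silylation, bromine–lithium exchange with retro-Brook (1,3 oxygen-to-carbon) silyl shift and O-triflation of the resulting lithium phenoxide is the standard one-flask access to 2-silylaryl triflates, and the exchange at −78 °C should be much faster than deprotonation of the allylic CH2 group.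

Step 3
Reactants: 5 4-allyl-2-methoxy-6-(trimethylsilyl)phenyl trifluoromethanesulfonate; 1 eugenol; 6 nonafluoro-1-iodobutane
Product: 10 5-allyl-1-(4-allyl-2-methoxyphenoxy)-2-iodo-3-methoxybenzene, via potassium eugenolate 7 (not isolated), via 5-allyl-3-methoxybenzyne 8 (not isolated), via C2 arylpotassium 9 (not isolated)
Conditions: 1, KH, THF, 0 °C; then 5, 6 (3 equiv), CsF, 18-crown-6, THF, 0 °C → rt, dark
Reagents that add atoms: nonafluoro-1-iodobutane (compound 6), FC(F)(F)C(F)(F)C(F)(F)C(F)(F)I
Why: Proposed new method: fluoride attacks silicon of 5 and triflate leaves to give aryne 8, phenoxide 7 adds to the aryne carbon remote from the methoxy group (C1 of ring B), and the aryl anion 9 formed at C2 takes iodine from 6 by halogenophilic substitution. The closest known reactions are the fluoride-induced O-arylation of phenols by arynes and the three-component amine–iodine and thiolate–iodine difunctionalisations of arynes that use perfluoroalkyl iodides as iodine donors; pairing an oxygen nucleophile with iodine transfer is the new element. No ring is closed and no stereocentre is formed. The step needs regioselective addition to an unsymmetrical aryne, and the methoxy group should secure it: the aryne is distorted so that C1 is the more linear and more electrophilic carbon, and attack there leaves the negative charge on C2 beside the inductively withdrawing oxygen. It also needs iodine transfer to outrun protonation of 9, which is favoured by a preformed alcohol-free phenoxide (KH leaves only H2), an aprotic solvent without acidic hydrogens and an excess of 6. Light is excluded to suppress radical perfluoroalkylation of the phenoxide.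

Step 4
Reactants: 10 5-allyl-1-(4-allyl-2-methoxyphenoxy)-2-iodo-3-methoxybenzene
Product: 13 dehydrodieugenol B (4-allyl-2-(4-allyl-2-methoxyphenoxy)-6-methoxyphenol), via arylmagnesium chloride 11 (not isolated), via dimethyl arylboronate 12 (not isolated)
Conditions: i-PrMgCl·LiCl, THF, −20 °C; B(OMe)3, −20 °C → rt; 30% H2O2, aq. NaOH, 0 °C
Reagents that add atoms: hydrogen peroxide, OO
Why: Iodine–magnesium exchange, borylation and alkaline peroxide oxidation (1,2-aryl shift from boron to oxygen) should convert the iodide into the phenol, since the two flanking oxygen substituents accelerate the exchange and terminal alkenes and aryl ethers are inert to i-PrMgCl at low temperature and to cold alkaline H2O2.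

Step 5
Reactants: 2 4-allyl-2-bromo-6-methoxyphenol
Product: 14 5-allyl-1-bromo-3-methoxy-2-(methoxymethoxy)benzene
Conditions: MOMCl, i-Pr2NEt, CH2Cl2, 0 °C → rt
Reagents that add atoms: chloromethyl methyl ether, COCCl
Why: O-alkylation of the phenol to its MOM acetal, a protecting group that should withstand the basic copper coupling and later leave under mild acid that does not touch allyl groups or methyl ethers.

Step 6
Reactants: 13 dehydrodieugenol B; 14 5-allyl-1-bromo-3-methoxy-2-(methoxymethoxy)benzene
Product: 15 5-allyl-1-[4-allyl-2-(4-allyl-2-methoxyphenoxy)-6-methoxyphenoxy]-3-methoxy-2-(methoxymethoxy)benzene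
Conditions: CuI (cat.), picolinic acid (cat.), K3PO4, DMSO, 90 °C
Reagents that add atoms: none
Why: Ullmann-type copper-catalysed C–O coupling of a phenol with an aryl bromide, run with the picolinate ligand system that is established for 2,6-disubstituted phenols and ortho-oxygenated aryl halides, and with K3PO4, which is not expected to move the allyl double bonds into conjugation.

Step 7
Reactants: 15 5-allyl-1-[4-allyl-2-(4-allyl-2-methoxyphenoxy)-6-methoxyphenoxy]-3-methoxy-2-(methoxymethoxy)benzene
Product: 16 4-allyl-2-[4-allyl-2-(4-allyl-2-methoxyphenoxy)-6-methoxyphenoxy]-6-methoxyphenol (target)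
Conditions: conc. HCl (cat.), MeOH, 40 °C
Reagents that add atoms: none
Why: Acid-catalysed cleavage of the MOM acetal by transacetalisation with methanol, under which diaryl ethers, aryl methyl ethers and terminal alkenes should be stable.

**Compound list**
1 | eugenol (4-allyl-2-methoxyphenol) | C=CCc1ccc(O)c(OC)c1 | starting material
2 | 4-allyl-2-bromo-6-methoxyphenol | C=CCc1cc(Br)c(O)c(OC)c1 | intermediate
3 | (4-allyl-2-bromo-6-methoxyphenoxy)trimethylsilane (not isolated) | C=CCc1cc(Br)c(O[Si](C)(C)C)c(OC)c1 | intermediate
4 | lithium 4-allyl-2-methoxy-6-(trimethylsilyl)phenoxide (not isolated) | C=CCc1cc(OC)c([O-])c([Si](C)(C)C)c1.[Li+] | intermediate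
5 | 4-allyl-2-methoxy-6-(trimethylsilyl)phenyl trifluoromethanesulfonate | C=CCc1cc(OC)c(OS(=O)(=O)C(F)(F)F)c([Si](C)(C)C)c1 | intermediate
6 | nonafluoro-1-iodobutane | FC(F)(F)C(F)(F)C(F)(F)C(F)(F)I | starting material
7 | potassium 4-allyl-2-methoxyphenoxide (potassium eugenolate; not isolated) | C=CCc1ccc([O-])c(OC)c1.[K+] | intermediate
8 | 5-allyl-3-methoxybenzyne (5-allyl-1,2-didehydro-3-methoxybenzene; not isolated) | C=CCC1=CC#CC(OC)=C1 | intermediate
9 | potassium 4-allyl-2-(4-allyl-2-methoxyphenoxy)-6-methoxybenzen-1-ide (not isolated) | C=CCc1ccc(Oc2cc(CC=C)cc(OC)[c-]2)c(OC)c1.[K+] | intermediate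
10 | 5-allyl-1-(4-allyl-2-methoxyphenoxy)-2-iodo-3-methoxybenzene | C=CCc1ccc(Oc2cc(CC=C)cc(OC)c2I)c(OC)c1 | intermediate
11 | [4-allyl-2-(4-allyl-2-methoxyphenoxy)-6-methoxyphenyl]magnesium chloride (not isolated) | C=CCc1ccc(Oc2cc(CC=C)cc(OC)c2[Mg]Cl)c(OC)c1 | intermediate
12 | dimethyl [4-allyl-2-(4-allyl-2-methoxyphenoxy)-6-methoxyphenyl]boronate (not isolated) | C=CCc1ccc(Oc2cc(CC=C)cc(OC)c2B(OC)OC)c(OC)c1 | intermediate
13 | dehydrodieugenol B (4-allyl-2-(4-allyl-2-methoxyphenoxy)-6-methoxyphenol) | C=CCc1ccc(Oc2cc(CC=C)cc(OC)c2O)c(OC)c1 | intermediate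
14 | 5-allyl-1-bromo-3-methoxy-2-(methoxymethoxy)benzene | C=CCc1cc(Br)c(OCOC)c(OC)c1 | intermediate
15 | 5-allyl-1-[4-allyl-2-(4-allyl-2-methoxyphenoxy)-6-methoxyphenoxy]-3-methoxy-2-(methoxymethoxy)benzene | C=CCc1ccc(Oc2cc(CC=C)cc(OC)c2Oc2cc(CC=C)cc(OC)c2OCOC)c(OC)c1 | intermediate
16 | 4-allyl-2-[4-allyl-2-(4-allyl-2-methoxyphenoxy)-6-methoxyphenoxy]-6-methoxyphenol | C=CCc1ccc(Oc2cc(CC=C)cc(OC)c2Oc2cc(CC=C)cc(OC)c2O)c(OC)c1 | target

Total steps: 7. Longest linear sequence: 6 (steps 1, 2, 3, 4, 6, 7); step 5 is a one-step branch from compound 2.

**Steps most likely to fail**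

Step 3. The aryl anion may be protonated before iodine transfer, by adventitious water or by allylic CH2 groups, which would give the iodine-free diaryl ether. The phenoxide may also be consumed by the iodine donor through electron transfer, or the aryl anion may add to a second aryne. Fallback with known chemistry, setting out from eugenol 1 and bromide 14: copper-catalysed Ullmann coupling (CuI, picolinic acid, K3PO4, DMSO, 90 °C) should give the methoxymethyl ether of dehydrodieugenol B F1. HCl in methanol then frees the phenol, and the route is rejoined at compound 13; steps 2 to 4 are not needed in that case.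

Step 6. Copper insertion into the hindered, electron-rich bromide and approach of the 2,6-disubstituted phenoxide may be slow, so that conversion stalls and prolonged heating with base starts to shift allyl groups to propenyl groups. Fallback, open once step 3 has been reduced to practice, setting out from phenol 13: deprotonation with KH gives the potassium phenoxide of dehydrodieugenol B F2. This is added to aryne 8, released from 5 with CsF and 18-crown-6 in the presence of 6, which gives the ring C aryl anion F3 and, after iodine transfer, 5-allyl-1-(4-allyl-2-methoxyphenoxy)-2-(5-allyl-2-iodo-3-methoxyphenoxy)-3-methoxybenzene F4. Aryne additions are little affected by steric hindrance at the nucleophile. Exchange with i-PrMgCl·LiCl to the arylmagnesium chloride F5, borylation with B(OMe)3 to the dimethyl boronate F6 and alkaline H2O2 oxidation then lead directly to target 16, without any protecting group.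

Step 1. NBS may be taken up by the alkene or a second bromine may enter, so that the monobromophenol is not obtained cleanly. Fallback, setting out from eugenol 1: two equivalents of Br2 in CH2Cl2 at 0 °C saturate the alkene and brominate the ring ortho to the hydroxyl group, giving racemic 2-bromo-4-(2,3-dibromopropyl)-6-methoxyphenol F7. Zn dust in AcOH/EtOH then removes only the vicinal bromines by reductive elimination and restores the allyl group, arriving at compound 2.

**Further compounds**
F1 | step 3 | 5-allyl-1-(4-allyl-2-methoxyphenoxy)-3-methoxy-2-(methoxymethoxy)benzene | C=CCc1ccc(Oc2cc(CC=C)cc(OC)c2OCOC)c(OC)c1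
F2 | step 6 | potassium 4-allyl-2-(4-allyl-2-methoxyphenoxy)-6-methoxyphenoxide | C=CCc1ccc(Oc2cc(CC=C)cc(OC)c2[O-])c(OC)c1.[K+]
F3 | step 6 | potassium 4-allyl-2-[4-allyl-2-(4-allyl-2-methoxyphenoxy)-6-methoxyphenoxy]-6-methoxybenzen-1-ide | C=CCc1ccc(Oc2cc(CC=C)cc(OC)c2Oc2cc(CC=C)cc(OC)[c-]2)c(OC)c1.[K+]
F4 | step 6 | 5-allyl-1-(4-allyl-2-methoxyphenoxy)-2-(5-allyl-2-iodo-3-methoxyphenoxy)-3-methoxybenzene | C=CCc1ccc(Oc2cc(CC=C)cc(OC)c2Oc2cc(CC=C)cc(OC)c2I)c(OC)c1
F5 | step 6 | {4-allyl-2-[4-allyl-2-(4-allyl-2-methoxyphenoxy)-6-methoxyphenoxy]-6-methoxyphenyl}magnesium chloride | C=CCc1ccc(Oc2cc(CC=C)cc(OC)c2Oc2cc(CC=C)cc(OC)c2[Mg]Cl)c(OC)c1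
F6 | step 6 | dimethyl {4-allyl-2-[4-allyl-2-(4-allyl-2-methoxyphenoxy)-6-methoxyphenoxy]-6-methoxyphenyl}boronate | C=CCc1ccc(Oc2cc(CC=C)cc(OC)c2Oc2cc(CC=C)cc(OC)c2B(OC)OC)c(OC)c1
F7 | step 1 | 2-bromo-4-(2,3-dibromopropyl)-6-methoxyphenol (racemic) | COc1cc(CC(Br)CBr)cc(Br)c1O
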